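**Retrosynthetic overview**
- Feature: in the 1,2-dioxolane ring (O–O–C3–C4–C5, with C1 the carboxyl carbon) both peroxy-bearing carbons, C3 and C5, are quaternary and only the C4 methylene lies between them. C3 therefore maps onto a ketone-level peroxycarbenium carbon and C4–C5 onto a 2-methylalk-1-ene.
- Last disconnections: hydrolysis of the C1 ester and the E-alkene C12=C13 (Julia–Kocienski, C12 aldehyde plus the C13–C17 phenyltetrazolyl sulfone). No second π nucleophile is then present when the ring is made.
- Key disconnection: the C3–C4 and O–C5 bonds form in one cationic [3+2] annulation of a C1–C3 silylperoxy ketal with the C4–C12 alkene. This closes the only non-aromatic ring.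
- Fragments: the alkene comes from (R)-citronellal (C7 bought) by methyl addition and oxidation at C5, cross metathesis with methyl acrylate (C11–C12), hydrogenation, methylenation (C4), reduction and silylation. The ketal comes from ozonolysis of methyl 3-methylbut-3-enoate in methanol.

Key step: step 12

Remark on numbering: C1 is the carboxyl carbon, C2 its CH2, C3–C4–C5 the ring carbons, C6 a CH2, C7 the methyl-bearing stereocentre, C8–C11 are CH2 groups, then C12=C13, C14–C15 and C16=C17–Ph.
Assumption: the dioxolane diastereomers formed in step 12 can be separated by chromatography. All peroxides are handled cold, dilute and on a small scale.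

**Step 1**
Reactants: 1 (R)-citronellal
Product: 2 (4R)-4,8-dimethylnon-7-en-2-ol (both C2 epimers)
Conditions: MeMgBr, Et2O, −78 to 0 °C
Reagents that add atoms: methylmagnesium bromide, C[Mg]Br
Why: Grignard addition to the unhindered aldehyde brings in the future C5 methyl group; the new carbinol centre forms without control and is erased in step 2, and C7 is not touched.

**Step 2**
Reactants: 2 (4R)-4,8-dimethylnon-7-en-2-ol
Product: 3 (R)-4,8-dimethylnon-7-en-2-one
Conditions: Dess–Martin periodinane, CH2Cl2, 0 °C to rt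
Reagents that add atoms: none
Why: Dess–Martin oxidation of the secondary alcohol is mild and leaves the trisubstituted alkene alone, and C7 sits β to the new ketone, so enolisation cannot epimerise it.

**Step 3**
Reactants: 3 (R)-4,8-dimethylnon-7-en-2-one
Product: 4 methyl (2E,6R)-6-methyl-8-oxonon-2-enoate
Conditions: methyl acrylate (excess), second-generation Hoveyda–Grubbs catalyst (cat.), CH2Cl2, 40 °C
Reagents that add atoms: methyl acrylate, C=CC(=O)OC
Why: Olefin cross metathesis of a prenyl-type alkene with an acrylate is an established pairing driven by loss of volatile isobutene, and it exchanges the isopropylidene end for the C11–C12 unit in one operation; the expected E geometry is irrelevant because the alkene is saturated next.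

**Step 4**
Reactants: 4 methyl (2E,6R)-6-methyl-8-oxonon-2-enoate
Product: 5 methyl (R)-6-methyl-8-oxononanoate
Conditions: H2 (1 atm), 10% Pd/C, EtOAc, rt
Reagents that add atoms: none
Why: Heterogeneous catalytic hydrogenation saturates the disubstituted enoate alkene long before the ketone or ester can react, and no stereocentre is formed or touched.

**Step 5**
Reactants: 5 methyl (R)-6-methyl-8-oxononanoate
Product: 6 methyl (R)-6,8-dimethylnon-8-enoate
Conditions: Ph3PCH3Br, n-BuLi, THF, 0 °C; then 5, 0 °C to rt
Reagents that add atoms: methyltriphenylphosphonium bromide, C[P+](c1ccccc1)(c1ccccc1)c1ccccc1.[Br-]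
Why: In this Wittig methylenation the non-stabilised ylide adds to the methyl ketone much faster than to the ester, so a small excess turns C5=O into the C5=C4H2 alkene, and the basic ylide cannot epimerise C7 because it is β to the carbonyl.

**Step 6**
Reactants: 6 methyl (R)-6,8-dimethylnon-8-enoate
Product: 7 (R)-6,8-dimethylnon-8-en-1-ol
Conditions: LiAlH4, Et2O, 0 °C
Reagents that add atoms: none
Why: Hydride reduction of the ester gives the primary C12 alcohol and leaves the unactivated 1,1-disubstituted alkene untouched.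

**Step 7**
Reactants: 7 (R)-6,8-dimethylnon-8-en-1-ol
Product: 8 (R)-tert-butyl[(6,8-dimethylnon-8-en-1-yl)oxy]diphenylsilane
Conditions: TBDPSCl, imidazole, CH2Cl2, rt
Reagents that add atoms: tert-butylchlorodiphenylsilane, CC(C)(C)[Si](Cl)(c1ccccc1)c1ccccc1
Why: This is standard silyl ether formation, and the TBDPS group is chosen because it withstands SnCl4 at low temperature and cannot compete as a nucleophile in step 12.

**Step 8**
Reactants: 9 methyl 3-methylbut-3-enoate
Product: 11 methyl 3-hydroperoxy-3-methoxybutanoate (racemic), via carbonyl oxide 10 (not isolated)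
Conditions: O3, CH2Cl2/MeOH, −78 °C; N2 purge, no reductant, concentration below 20 °C
Reagents that add atoms: ozone, [O-][O+]=O; methanol, CO
Why: In this Criegee ozonolysis in a participating solvent the 1,1-disubstituted alkene is cleaved to formaldehyde and the more substituted carbonyl oxide 10, which methanol traps as the hydroperoxy ketal; the racemic ketal centre does not matter because it is flattened in step 12.

**Step 9**
Reactants: 11 methyl 3-hydroperoxy-3-methoxybutanoate
Product: 12 methyl 3-methoxy-3-(triethylsilylperoxy)butanoate (racemic)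
Conditions: Et3SiCl, imidazole, DMF, 0 °C
Reagents that add atoms: chlorotriethylsilane, CC[Si](Cl)(CC)CC
Why: O-Silylation of the acidic hydroperoxide with a weak base is fast at 0 °C, which should forestall β-elimination next to the ester, and the triethylsilyl group later serves as the leaving group on oxygen.

**Step 10**
Reactants: 13 (E)-5-phenylpent-4-en-1-ol
Product: 14 1-phenyl-5-{[(4E)-5-phenylpent-4-en-1-yl]sulfanyl}-1H-tetrazole
Conditions: 1-phenyl-1H-tetrazole-5-thiol, PPh3, DIAD, THF, 0 °C to rt
Reagents that add atoms: 1-phenyl-1H-tetrazole-5-thiol, Sc1nnnn1-c1ccccc1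
Why: In this Mitsunobu thioetherification the acidic tetrazolethiol displaces the activated primary alcohol by SN2 without touching the styryl alkene.

**Step 11**
Reactants: 14 1-phenyl-5-{[(4E)-5-phenylpent-4-en-1-yl]sulfanyl}-1H-tetrazole
Product: 16 1-phenyl-5-{[(4E)-5-phenylpent-4-en-1-yl]sulfonyl}-1H-tetrazole, via sulfoxide 15 (not isolated)
Conditions: (NH4)6Mo7O24·4H2O (cat.), 30% aq H2O2, EtOH, 0 °C to rt
Reagents that add atoms: hydrogen peroxide, OO
Why: Molybdate-catalysed peroxide oxidation takes the sulfide through sulfoxide 15 to the sulfone and is selective for sulfur over the conjugated alkene, which a peracid would not guarantee.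

**Step 12**
Reactants: 8 (R)-tert-butyl[(6,8-dimethylnon-8-en-1-yl)oxy]diphenylsilane; 12 methyl 3-methoxy-3-(triethylsilylperoxy)butanoate
Product: 19 methyl 2-[(3S,5R)-5-{(2R)-7-[(tert-butyldiphenylsilyl)oxy]-2-methylheptyl}-3,5-dimethyl-1,2-dioxolan-3-yl]acetate, via peroxycarbenium ion 17 (not isolated), via tertiary C5 cation 18 (not isolated)
Conditions: 12 in excess, SnCl4 (1 equiv per 12), CH2Cl2, −78 °C; aq NaHCO3 quench; SiO2 chromatography, then normal-phase HPLC
Reagents that add atoms: none
Why: SnCl4 takes the methoxy group from 12 and flattens the ketal carbon to the silylperoxy-stabilised cation 17, so the racemic nature of 12 is of no consequence, and the CH2 terminus of 8 (C4) then bonds to C3 and leaves the tertiary C5 cation 18. The silylated peroxy oxygen captures C5 and the Et3Si group departs, which completes a stepwise cationic [3+2] annulation of the known type in which Lewis acids join silyl peroxyketals and alkenes to 1,2-dioxolanes. The single ring closes by oxygen attack on a free tertiary cation in a five-membered mode (5-endo only if counted on the former C4=C5 alkene, whose π bond is already spent, so no stereoelectronic penalty applies). C3 is fixed in the C–C bond formation and C5 in the ring closure; because 18 can rotate about C4–C5 before closing, their relation is decided by sterics in the closing envelope, where the CH2CO2Me arm and the branched C6 chain avoid a 1,3-cis contact and the ring methyls end up trans, a preference that should be only modest. The C7 centre lies outside the ring and should not bias the C5 face, so the wanted (3S,5R,7R) isomer has to be separated from its (3R,5S,7R) partner and from the two cis isomers, all of which are diastereomers. The step needs Markovnikov regiochemistry, which the 1,1-disubstituted alkene secures, and chemoselectivity, which is secured because 8 holds no other π nucleophile and its TBDPS ether and the methyl ester withstand SnCl4 at −78 °C.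

**Step 13**
Reactants: 19 methyl 2-[(3S,5R)-5-{(2R)-7-[(tert-butyldiphenylsilyl)oxy]-2-methylheptyl}-3,5-dimethyl-1,2-dioxolan-3-yl]acetate
Product: 20 methyl 2-{(3S,5R)-5-[(2R)-7-hydroxy-2-methylheptyl]-3,5-dimethyl-1,2-dioxolan-3-yl}acetate
Conditions: Bu4NF, AcOH (1:1), THF, 0 °C to rt
Reagents that add atoms: none
Why: Fluoride-mediated silyl ether cleavage is driven by the Si–F bond, and the acetic acid buffer keeps the medium too weakly basic to remove C2–H and open the dioxolane by β-elimination.

**Step 14**
Reactants: 20 methyl 2-{(3S,5R)-5-[(2R)-7-hydroxy-2-methylheptyl]-3,5-dimethyl-1,2-dioxolan-3-yl}acetate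
Product: 21 methyl 2-{(3S,5R)-3,5-dimethyl-5-[(2R)-2-methyl-7-oxoheptyl]-1,2-dioxolan-3-yl}acetate
Conditions: Dess–Martin periodinane, CH2Cl2, 0 °C to rt
Reagents that add atoms: none
Why: Dess–Martin oxidation stops at the C12 aldehyde under non-basic, non-reducing conditions that leave the O–O bond and the ester intact.

**Step 15**
Reactants: 21 methyl 2-{(3S,5R)-3,5-dimethyl-5-[(2R)-2-methyl-7-oxoheptyl]-1,2-dioxolan-3-yl}acetate; 16 1-phenyl-5-{[(4E)-5-phenylpent-4-en-1-yl]sulfonyl}-1H-tetrazole
Product: 23 methyl 2-{(3S,5R)-3,5-dimethyl-5-[(2R,7E,11E)-2-methyl-12-phenyldodeca-7,11-dien-1-yl]-1,2-dioxolan-3-yl}acetate, via potassiated sulfone 22 (not isolated)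
Conditions: 16, KN(SiMe3)2, DME, −60 °C; then 21, −60 °C to rt
Reagents that add atoms: none
Why: In this Julia–Kocienski olefination the pre-formed carbanion 22 adds to the aldehyde faster than it removes C2–H or attacks the hindered O–O bond, and the open transition state favoured by a phenyltetrazolyl sulfone with a potassium counter-ion in DME should give the E C12=C13 alkene.

**Step 16**
Reactants: 23 methyl 2-{(3S,5R)-3,5-dimethyl-5-[(2R,7E,11E)-2-methyl-12-phenyldodeca-7,11-dien-1-yl]-1,2-dioxolan-3-yl}acetate
Product: 25 2-{(3S,5R)-3,5-dimethyl-5-[(2R,7E,11E)-2-methyl-12-phenyldodeca-7,11-dien-1-yl]-1,2-dioxolan-3-yl}acetic acid (target), via lithium carboxylate 24 (not isolated)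
Conditions: LiOH, THF/H2O, 0 °C to rt; then 1 M HCl to pH 3
Reagents that add atoms: lithium hydroxide, [Li+].[OH-]
Why: In this saponification hydroxide attacks the unhindered methyl ester carbonyl faster than it removes C2–H, and once carboxylate 24 has formed further enolisation is disfavoured, so the C3–O bond and all stereocentres should persist through the mild acidification.

**Compound list**
1 | (R)-citronellal | C[C@H](CCC=C(C)C)CC=O | starting material
2 | (4R)-4,8-dimethylnon-7-en-2-ol (C2 epimers) | C[C@H](CCC=C(C)C)CC(C)O | intermediate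
3 | (R)-4,8-dimethylnon-7-en-2-one | C[C@H](CCC=C(C)C)CC(C)=O | intermediate
4 | methyl (2E,6R)-6-methyl-8-oxonon-2-enoate | C[C@H](CC/C=C/C(=O)OC)CC(C)=O | intermediate
5 | methyl (R)-6-methyl-8-oxononanoate | C[C@H](CCCCC(=O)OC)CC(C)=O | intermediate
6 | methyl (R)-6,8-dimethylnon-8-enoate | C[C@H](CCCCC(=O)OC)CC(C)=C | intermediate
7 | (R)-6,8-dimethylnon-8-en-1-ol | C[C@H](CCCCCO)CC(C)=C | intermediate
8 | (R)-tert-butyl[(6,8-dimethylnon-8-en-1-yl)oxy]diphenylsilane | C[C@H](CCCCCO[Si](c1ccccc1)(c1ccccc1)C(C)(C)C)CC(C)=C | intermediate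
9 | methyl 3-methylbut-3-enoate | COC(=O)CC(C)=C | starting material
10 | carbonyl oxide of methyl acetoacetate (not isolated) | COC(=O)CC(C)=[O+][O-] | intermediate
11 | methyl 3-hydroperoxy-3-methoxybutanoate (racemic) | COC(=O)CC(C)(OC)OO | intermediate
12 | methyl 3-methoxy-3-(triethylsilylperoxy)butanoate (racemic) | COC(=O)CC(C)(OC)OO[Si](CC)(CC)CC | intermediate
13 | (E)-5-phenylpent-4-en-1-ol | OCCC/C=C/c1ccccc1 | starting material
14 | 1-phenyl-5-{[(4E)-5-phenylpent-4-en-1-yl]sulfanyl}-1H-tetrazole | C(CC/C=C/c1ccccc1)Sc1nnnn1-c1ccccc1 | intermediate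
15 | corresponding sulfoxide (racemic at sulfur, not isolated) | O=S(CCC/C=C/c1ccccc1)c1nnnn1-c1ccccc1 | intermediate
16 | 1-phenyl-5-{[(4E)-5-phenylpent-4-en-1-yl]sulfonyl}-1H-tetrazole | O=S(=O)(CCC/C=C/c1ccccc1)c1nnnn1-c1ccccc1 | intermediate
17 | triethylsilylperoxy carbenium ion at C3 (not isolated) | COC(=O)CC(C)=[O+]O[Si](CC)(CC)CC | intermediate
18 | tertiary C5 carbocation after C3–C4 bond formation (not isolated) | C[C@H](CCCCCO[Si](c1ccccc1)(c1ccccc1)C(C)(C)C)C[C+](C)CC(C)(CC(=O)OC)OO[Si](CC)(CC)CC | intermediate
19 | methyl 2-[(3S,5R)-5-{(2R)-7-[(tert-butyldiphenylsilyl)oxy]-2-methylheptyl}-3,5-dimethyl-1,2-dioxolan-3-yl]acetate | C[C@H](CCCCCO[Si](c1ccccc1)(c1ccccc1)C(C)(C)C)C[C@]1(C)C[C@@](C)(CC(=O)OC)OO1 | intermediate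
20 | methyl 2-{(3S,5R)-5-[(2R)-7-hydroxy-2-methylheptyl]-3,5-dimethyl-1,2-dioxolan-3-yl}acetate | C[C@H](CCCCCO)C[C@]1(C)C[C@@](C)(CC(=O)OC)OO1 | intermediate
21 | methyl 2-{(3S,5R)-3,5-dimethyl-5-[(2R)-2-methyl-7-oxoheptyl]-1,2-dioxolan-3-yl}acetate | C[C@H](CCCCC=O)C[C@]1(C)C[C@@](C)(CC(=O)OC)OO1 | intermediate
22 | potassium α-sulfonyl carbanion of 16 (not isolated) | [K+].[CH-](CC/C=C/c1ccccc1)S(=O)(=O)c1nnnn1-c1ccccc1 | intermediate
23 | methyl 2-{(3S,5R)-3,5-dimethyl-5-[(2R,7E,11E)-2-methyl-12-phenyldodeca-7,11-dien-1-yl]-1,2-dioxolan-3-yl}acetate | C[C@H](CCCC/C=C/CC/C=C/c1ccccc1)C[C@]1(C)C[C@@](C)(CC(=O)OC)OO1 | intermediate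
24 | lithium carboxylate of the target (not isolated) | C[C@H](CCCC/C=C/CC/C=C/c1ccccc1)C[C@]1(C)C[C@@](C)(CC(=O)[O-])OO1.[Li+] | intermediate
25 | 2-{(3S,5R)-3,5-dimethyl-5-[(2R,7E,11E)-2-methyl-12-phenyldodeca-7,11-dien-1-yl]-1,2-dioxolan-3-yl}acetic acid | C[C@H](CCCC/C=C/CC/C=C/c1ccccc1)C[C@]1(C)C[C@@](C)(CC(=O)O)OO1 | target

Total step count: 16.
Longest linear sequence: 12 (steps 1–7 and 12–16).

**Steps most likely to fail**

**1. Step 12.**
- What may go wrong: the ester next to C3 slows ionisation and destabilises the cation. Proton loss, chloride capture or O–O heterolysis may then outrun ring closure, and the preference for the trans ring may be weak.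
- Fallback: it sets out from 8 and comes back at 19. The ring is built outward from C5 and the C2–C3 bond is made last.
- A Me2AlCl-promoted carbonyl-ene reaction of 8 with acetaldehyde (CH2Cl2, −78 to 0 °C) should give the exo-methylene homoallylic alcohol F1 together with its trisubstituted alkene isomer F2.
- Both converge in a Mukaiyama–Isayama peroxysilylation (Co(acac)2 cat., O2, Et3SiH, 1,2-dichloroethane, rt), because hydrogen-atom delivery to either alkene leads to the same tertiary C5 radical. The product is the triethylsilylperoxy alcohol F3.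
- Dess–Martin oxidation gives the β-silylperoxy ketone F4.
- Catalytic TsOH in methanol should strip the peroxy silyl group and close the ring directly to the 3-methoxy-1,2-dioxolane F5.
- TiCl4 and 1-(tert-butyldimethylsilyloxy)-1-methoxyethene (CH2Cl2, −78 °C) then replace the C3 methoxy group by the acetate arm. This Lewis-acid substitution of 3-alkoxy-1,2-dioxolanes by silyl ketene acetals is a known reaction type, and it should deliver the nucleophile to the face away from the larger C5 substituent.
- This gives 19 after the same separation of C5 epimers.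

**2. Step 9.**
- What may go wrong: under the silylation conditions the hydroperoxide may close onto the neighbouring ester, or removal of C2–H may expel methoxide or the peroxy group. Either process destroys the ketal before it is capped.
- Fallback: it sets out from 8 and comes back at 19, with C1 carried at the alcohol oxidation level so that no acidic C2–H or nearby ester carbonyl is present.
- The catalogue compound 3-methylbut-3-en-1-yl acetate F6 is ozonised in CH2Cl2/MeOH at −78 °C to 3-hydroperoxy-3-methoxybutyl acetate F7.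
- Silylation (Et3SiCl, imidazole) gives 3-methoxy-3-(triethylsilylperoxy)butyl acetate F8.
- Annulation of F8 with 8 (SnCl4, CH2Cl2, −78 °C), followed by separation, should give the dioxolanylethyl acetate F9.
- K2CO3 in MeOH frees the dioxolanylethanol F10.
- TEMPO (cat.) with PhI(OAc)2 in MeCN/H2O oxidises it to the silyloxy dioxolane acetic acid F11.
- Me3SiCHN2 in toluene/MeOH then gives 19.

**3. Step 15.**
- What may go wrong: proton transfer from C2–H or from the aldehyde α-position to the carbanion, followed by β-elimination that opens the dioxolane, and erosion of the E selectivity.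
- Fallback: it sets out from 20 and 13 and comes back at 23, with the roles of the two partners exchanged.
- Mitsunobu reaction of 20 with 1-phenyl-1H-tetrazole-5-thiol (PPh3, DIAD, THF) gives the dioxolane tetrazolyl sulfide F12.
- (NH4)6Mo7O24·4H2O with H2O2 in EtOH gives the dioxolane tetrazolyl sulfone F13.
- Separately, Dess–Martin oxidation of 13 gives (E)-5-phenylpent-4-enal F14.
- KN(SiMe3)2 is then added last to a cold DME solution of F13 and excess F14 (Barbier mode). The base meets the most acidic site, the sulfone α-CH2, and the carbanion is trapped at once by the simple aldehyde.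
- This should give 23.

**Further compounds**
F1 | step 12 | (6R)-11-[(tert-butyldiphenylsilyl)oxy]-6-methyl-4-methylideneundecan-2-ol (C2 epimers) | C[C@H](CCCCCO[Si](c1ccccc1)(c1ccccc1)C(C)(C)C)CC(=C)CC(C)O
F2 | step 12 | (6R)-11-[(tert-butyldiphenylsilyl)oxy]-4,6-dimethylundec-4-en-2-ol (alkene and C2 isomers) | C[C@H](CCCCCO[Si](c1ccccc1)(c1ccccc1)C(C)(C)C)C=C(C)CC(C)O
F3 | step 12 | (6R)-11-[(tert-butyldiphenylsilyl)oxy]-4,6-dimethyl-4-(triethylsilylperoxy)undecan-2-ol (C2 and C4 epimers) | C[C@H](CCCCCO[Si](c1ccccc1)(c1ccccc1)C(C)(C)C)CC(C)(CC(C)O)OO[Si](CC)(CC)CC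
F4 | step 12 | (6R)-11-[(tert-butyldiphenylsilyl)oxy]-4,6-dimethyl-4-(triethylsilylperoxy)undecan-2-one (C4 epimers) | C[C@H](CCCCCO[Si](c1ccccc1)(c1ccccc1)C(C)(C)C)CC(C)(CC(C)=O)OO[Si](CC)(CC)CC
F5 | step 12 | tert-butyl{[(6R)-7-(5-methoxy-3,5-dimethyl-1,2-dioxolan-3-yl)-6-methylheptyl]oxy}diphenylsilane (ring epimers) | C[C@H](CCCCCO[Si](c1ccccc1)(c1ccccc1)C(C)(C)C)CC1(C)CC(C)(OC)OO1
F6 | step 9 | 3-methylbut-3-en-1-yl acetate | CC(=C)CCOC(C)=O
F7 | step 9 | 3-hydroperoxy-3-methoxybutyl acetate (racemic) | CC(=O)OCCC(C)(OC)OO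
F8 | step 9 | 3-methoxy-3-(triethylsilylperoxy)butyl acetate (racemic) | CC(=O)OCCC(C)(OC)OO[Si](CC)(CC)CC
F9 | step 9 | 2-[(3R,5R)-5-{(2R)-7-[(tert-butyldiphenylsilyl)oxy]-2-methylheptyl}-3,5-dimethyl-1,2-dioxolan-3-yl]ethyl acetate | C[C@H](CCCCCO[Si](c1ccccc1)(c1ccccc1)C(C)(C)C)C[C@]1(C)C[C@@](C)(CCOC(C)=O)OO1
F10 | step 9 | 2-[(3R,5R)-5-{(2R)-7-[(tert-butyldiphenylsilyl)oxy]-2-methylheptyl}-3,5-dimethyl-1,2-dioxolan-3-yl]ethan-1-ol | C[C@H](CCCCCO[Si](c1ccccc1)(c1ccccc1)C(C)(C)C)C[C@]1(C)C[C@@](C)(CCO)OO1
F11 | step 9 | 2-[(3S,5R)-5-{(2R)-7-[(tert-butyldiphenylsilyl)oxy]-2-methylheptyl}-3,5-dimethyl-1,2-dioxolan-3-yl]acetic acid | C[C@H](CCCCCO[Si](c1ccccc1)(c1ccccc1)C(C)(C)C)C[C@]1(C)C[C@@](C)(CC(=O)O)OO1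
F12 | step 15 | methyl 2-[(3S,5R)-3,5-dimethyl-5-{(2R)-2-methyl-7-[(1-phenyl-1H-tetrazol-5-yl)sulfanyl]heptyl}-1,2-dioxolan-3-yl]acetate | C[C@H](CCCCCSc1nnnn1-c1ccccc1)C[C@]1(C)C[C@@](C)(CC(=O)OC)OO1
F13 | step 15 | methyl 2-[(3S,5R)-3,5-dimethyl-5-{(2R)-2-methyl-7-[(1-phenyl-1H-tetrazol-5-yl)sulfonyl]heptyl}-1,2-dioxolan-3-yl]acetate | C[C@H](CCCCCS(=O)(=O)c1nnnn1-c1ccccc1)C[C@]1(C)C[C@@](C)(CC(=O)OC)OO1
F14 | step 15 | (E)-5-phenylpent-4-enal | O=CCC/C=C/c1ccccc1
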